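A per cent of excess means nothing until its base is named, and two chemists looking at these flasks name different bases. Each flask holds a racemic substrate under held gas with a single-handed catalyst.

common to all: left-handed substrate 20 mM; right-handed substrate 20 mM; gas 1.5 mM (held)

|  | free catalyst | remark | time |
|---|---|---|---|
| alpha | 0.11 mM | run made earlier |  |
| epsilon | 0.46 mM | run made earlier |  |
| beta | 1.7 mM | run made earlier |  |
| summer | 0.25 mM |  | 20 h |
| dawn | 0.12 mM |  | 20 h |
| winter | 0.40 mM |  | 20 h |
| spring | 1.2 mM |  | 20 h |
| autumn | 1.5 mM |  | 20 h |
| noon | 0.80 mM |  | 20 h |

- alpha (time / h: left-handed product / %, right-handed product / %): 1.00: 6.2, 0.5; 2.00: 11.7, 0.1; 4.00: 17.2, 0.8; 8.00: 22.5, 0.3; 15.0: 25.2, 1.0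
- epsilon (time / h: left-handed product / %, right-handed product / %): 3.00: 36.9, 1.3; 6.00: 44.9, 2.1; 8.00: 45.9, 2.2; 12.0: 47.0, 2.3; 15.0: 47.3, 2.2
- beta (time / h: left-handed product / %, right-handed product / %): 3.00: 49.6, 4.3; 6.00: 50.0, 6.2; 8.00: 49.8, 7.4; 12.0: 49.9, 8.4; 15.0: 50.0, 9.0

(readings scatter by 0.3 percentage points)

- free catalyst is single-handed; left-handed substrate and right-handed substrate are mirror images of each other, charged as a racemate, each of them at the stated concentration
- the numbers in the tables scatter by 0.3 percentage points (one standard deviation)
- at the start none of the gas is in solution

* ranking by excess of left-handed product over right-handed product, from high to low, at 20 h (summer / dawn / winter / spring / autumn / noon)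
* the excess of left-handed product over right-handed product of the flask you put first, at 20 h
* the excess of left-handed product over right-handed product of the flask you put last, at 20 h

Both chemists start from the same reading: left-handed product stalls. In epsilon, left-handed product creeps from 47.0% to 47.3% between 12.0 h and 15.0 h, short of the left-handed substrate's half of the charge. Taking substrate as its charge minus its product, epsilon's last reading gives 6.35 mM⁻¹ for the left hand. This is the lifetime dose: the natural logarithm of charged over remaining substrate of one hand at the stall, divided by the catalyst charged. Alpha, a different flask, reads 6.37 mM⁻¹, so the dose looks frozen per mM. Beta's last reading of right-handed product, still up by 0.6 percentage points over its last interval, gives 0.117 mM⁻¹, and the ratio of the two doses, a selectivity factor, reads 54.3. In these flasks, with equal charges and the gas held, each hand's stalled product is then its charge times one minus the exponential of minus dose times catalyst, and the asked 20 h lies later than the last readings.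

The first chemist counts excess in points of the charge, left minus right. Epsilon's 45 points beats beta's 41 points, and the doses give noon 45 points against dawn's 26 points, so she expects a peak at middling catalyst. The second counts enantiomeric excess, left minus right over left plus right. At their last readings epsilon gives 91.1% and beta 69.5%, and in beta left-handed product reads 50.0% while right-handed product has climbed from 6.2% to 9.0%.

I side with the second, since excess between mirror images is conventionally a share of product. My reckoning gives dawn 94.9% and autumn 72.3%, and it ranks the flasks from high to low in order of rising catalyst, with dawn, which holds less catalyst than any other, first. The first chemist's count remains right for excess product per charge.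

The forecast, on her count, ranks noon > winter > spring > autumn > summer > dawn, with 45.4% for noon and 26.4% for dawn: “The optimum lies near 0.6–0.8 mM.”

The simulation gives dawn > summer > winter > noon > spring > autumn, with 95.0% first and 72.7% last. Dawn's catalyst stands 99.1% spent at 20.0 h, and at 200 h its excess is still 95.0%. The doses, applied to noon's 0.80 mM, give 83.5%, and the flask shows 83.8%.

    reagent + free catalyst + left-handed substrate → free catalyst + left-handed product (k = 18500 L² mol⁻² min⁻¹)
    reagent + free catalyst + right-handed substrate → free catalyst + right-handed product (k = 332 L² mol⁻² min⁻¹)
    2 reagent → self-condensation product (k = 10.2 L mol⁻¹ min⁻¹)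
    gas ⇌ reagent, rate k4*(csat - [reagent]) (kL = 0.353 min⁻¹)
    reagent + free catalyst → spent catalyst (k = 2.87 L mol⁻¹ min⁻¹)

For a neighbour of dawn charged with 0.48 mM, the doses give 89.2%. The computed flask gives 89.4%.

(The readings were generated by integration on assumed constants, and the scatter is random.)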